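Isoirigenin is disconnected at the C4–C4a bond of ring C, so the pyranone is closed last by an intramolecular Friedel–Crafts acylation. The step exploits the substitution pattern of ring A. Of the two carbons flanking the O1-bearing C8a, C8 already carries the methoxy group. C4a is therefore the only site a tethered acyl carbon can reach, and the 6-methoxy isomer cannot form. In one operation the step makes C4–C4a, closes ring C and completes the isoflavone skeleton. Its precursor is a tribenzyl-protected (Z)-3-aryloxy-2-arylacrylic acid, assembled by vinylic substitution of a ring B enol tosylate with a ring A phenol.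

Key step: step 13

Assumption: the vinylic substitution of step 11 is taken to run with retention, so the aryl vinyl ether ester and acid are drawn Z (any E isomer is carried along because the key step converges on Z); the ketene dithioacetal S-oxide is drawn without alkene or sulfoxide descriptors because both elements are erased one step later.

Step 1
Reactants: 1 2,4,6-trihydroxybenzaldehyde; 2 benzyl bromide
Product: 3 2,4-bis(benzyloxy)-6-hydroxybenzaldehyde
Conditions: 2 (2 equiv), K2CO3 (2 equiv), DMF, 0 °C → rt
Reagents that add atoms: benzyl bromide, BrCc1ccccc1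
Why: Williamson etherification in which the 4-OH and one ortho OH are alkylated, while the last ortho OH stays hydrogen-bonded to the formyl oxygen and is far less nucleophilic, so two equivalents of 2 should stop at the dibenzyl ether.

Step 2
Reactants: 3 2,4-bis(benzyloxy)-6-hydroxybenzaldehyde
Product: 4 2,4-bis(benzyloxy)-6-(methoxymethoxy)benzaldehyde
Conditions: NaH, MOMCl, THF/DMF, 0 °C → rt
Reagents that add atoms: chloromethyl methyl ether, COCCl
Why: Irreversible deprotonation breaks the chelate, and O-alkylation of the phenoxide (Williamson-type acetal protection) installs a group that is orthogonal to benzyl and stable to peracid, carbonate base and MeI.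

Step 3
Reactants: 4 2,4-bis(benzyloxy)-6-(methoxymethoxy)benzaldehyde
Product: 6 2,4-bis(benzyloxy)-6-(methoxymethoxy)phenol, via aryl formate 5 (not isolated)
Conditions: mCPBA, CH2Cl2, 0 °C → rt; aq NaHCO3 wash, solvent swap; K2CO3 (cat.), MeOH, 0 °C → rt
Reagents that add atoms: 3-chloroperbenzoic acid, O=C(OO)c1cccc(Cl)c1
Why: Baeyer–Villiger oxidation (the peracid form of the Dakin reaction, needed because no free ortho or para OH remains), in which the very electron-rich aryl group migrates in the Criegee adduct and mild methanolysis of the formate frees the phenol without touching the MOM or benzyl groups.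

Step 4
Reactants: 6 2,4-bis(benzyloxy)-6-(methoxymethoxy)phenol
Product: 7 1,5-bis(benzyloxy)-2-methoxy-3-(methoxymethoxy)benzene
Conditions: MeI, K2CO3, DMF, rt
Reagents that add atoms: iodomethane, CI
Why: Williamson methylation of the only free phenol places the future C8 methoxy group between the two differentiated oxygens.

Step 5
Reactants: 7 1,5-bis(benzyloxy)-2-methoxy-3-(methoxymethoxy)benzene
Product: 8 3,5-bis(benzyloxy)-2-methoxyphenol
Conditions: HCl (cat.), MeOH/THF, 40 °C
Reagents that add atoms: none
Why: Acid-catalysed acetal exchange removes the MOM group while aryl benzyl and methyl ethers are inert to dilute methanolic HCl, unmasking the oxygen that becomes O1 beside the methoxy-bearing carbon.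

Step 6
Reactants: 9 3-hydroxy-4,5-dimethoxybenzaldehyde; 2 benzyl bromide
Product: 10 3-(benzyloxy)-4,5-dimethoxybenzaldehyde
Conditions: 2, K2CO3, DMF, rt → 50 °C
Reagents that add atoms: benzyl bromide, BrCc1ccccc1
Why: Williamson etherification of the single phenol gives ring B the same protecting group as ring A, so one final operation removes all three.

Step 7
Reactants: 10 3-(benzyloxy)-4,5-dimethoxybenzaldehyde
Product: 11 1-(benzyloxy)-2,3-dimethoxy-5-[2-(methylsulfanyl)-2-(methylsulfinyl)ethenyl]benzene
Conditions: MeS(O)CH2SMe, benzyltrimethylammonium hydroxide (cat.), THF, reflux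
Reagents that add atoms: methyl (methylsulfanyl)methyl sulfoxide, CSCS(C)=O
Why: Knoevenagel-type condensation of the sulfur-stabilised carbanion with the non-enolisable aldehyde, followed by loss of water, gives a ketene dithioacetal S-oxide, which is a masked arylacetic acid.

Step 8
Reactants: 11 1-(benzyloxy)-2,3-dimethoxy-5-[2-(methylsulfanyl)-2-(methylsulfinyl)ethenyl]benzene
Product: 12 methyl 2-[3-(benzyloxy)-4,5-dimethoxyphenyl]acetate
Conditions: HCl (ca. 3 M in MeOH), rt → 50 °C
Reagents that add atoms: methanol, CO
Why: Acid-promoted, Pummerer-type methanolysis of the ketene dithioacetal S-oxide (protonation at the benzylic carbon, capture of the thionium ion by MeOH, expulsion of both sulfur groups) delivers the one-carbon-homologated ester directly, and aryl benzyl ethers tolerate methanolic HCl.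

Step 9
Reactants: 12 methyl 2-[3-(benzyloxy)-4,5-dimethoxyphenyl]acetate
Product: 13 methyl (Z)-2-[3-(benzyloxy)-4,5-dimethoxyphenyl]-3-hydroxyacrylate (chelated enol of the α-formyl ester)
Conditions: NaH, HCO2Me (excess), THF, 0 °C → rt; then 1 M HCl
Reagents that add atoms: methyl formate, COC=O
Why: Crossed Claisen condensation with a non-enolisable formate, driven to completion by formation of the stabilised sodium enolate of the product.

Step 10
Reactants: 13 methyl (Z)-2-[3-(benzyloxy)-4,5-dimethoxyphenyl]-3-hydroxyacrylate
Product: 14 methyl (Z)-2-[3-(benzyloxy)-4,5-dimethoxyphenyl]-3-(tosyloxy)acrylate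
Conditions: TsCl, N-methylimidazole, LiOH, MeCN, 0 °C → rt
Reagents that add atoms: 4-toluenesulfonyl chloride, Cc1ccc(cc1)S(=O)(=O)Cl
Why: Enol O-sulfonylation by the N-tosylimidazolium salt formed in situ, in which lithium bridges the enolate and ester oxygens and holds them cis, so the Z enol tosylate should result.

Step 11
Reactants: 8 3,5-bis(benzyloxy)-2-methoxyphenol; 14 methyl (Z)-2-[3-(benzyloxy)-4,5-dimethoxyphenyl]-3-(tosyloxy)acrylate
Product: 15 methyl (Z)-3-[3,5-bis(benzyloxy)-2-methoxyphenoxy]-2-[3-(benzyloxy)-4,5-dimethoxyphenyl]acrylate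
Conditions: K2CO3, DMF, rt
Reagents that add atoms: none
Why: Nucleophilic vinylic substitution by addition–elimination, in which the phenoxide adds to the β-carbon and the ester- and aryl-stabilised carbanion expels tosylate, normally with retention, fixing O1 next to the methoxy carbon before any ring is formed.

Step 12
Reactants: 15 methyl (Z)-3-[3,5-bis(benzyloxy)-2-methoxyphenoxy]-2-[3-(benzyloxy)-4,5-dimethoxyphenyl]acrylate
Product: 16 (Z)-3-[3,5-bis(benzyloxy)-2-methoxyphenoxy]-2-[3-(benzyloxy)-4,5-dimethoxyphenyl]acrylic acid
Conditions: LiOH, THF/H2O, rt → 40 °C; then 1 M HCl to pH 3, 0 °C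
Reagents that add atoms: lithium hydroxide, [Li+].[OH-]
Why: Saponification by acyl–oxygen cleavage, routine for aryloxyfumarate and β-aryloxyacrylate esters, should outrun attack at the β-carbon because the vinylogous carbonate is a weak Michael acceptor shielded by the α-aryl group, and methanol is left out so that no alkoxide can exchange with the aryloxy group.

Step 13
Reactants: 16 (Z)-3-[3,5-bis(benzyloxy)-2-methoxyphenoxy]-2-[3-(benzyloxy)-4,5-dimethoxyphenyl]acrylic acid
Product: 18 5,7-bis(benzyloxy)-3-[3-(benzyloxy)-4,5-dimethoxyphenyl]-8-methoxy-4H-chromen-4-one, via mixed trifluoroacetic anhydride 17 (not isolated)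
Conditions: (CF3CO)2O (1.5 equiv), CH2Cl2, 0 °C → rt
Reagents that add atoms: none
Why: Trifluoroacetic anhydride turns 16 into the mixed anhydride 17, which ionises with help from the CF3CO2H released to an acyl cation stabilised by the β-aryloxy oxygen; C4a of ring A attacks this carbon and loss of the C4a proton from the arenium ion restores aromaticity. The closest known reaction type is the intramolecular Friedel–Crafts acylation of β-aryloxyacrylic and aryloxyfumaric acids to chromones. Ring C closes in a 6-exo-trig mode at the anhydride carbonyl (6-exo-dig if the free acyl cation reacts), and C4–C4a is the only bond formed. No stereocentre is created; the only geometric demand is the Z alkene, which is set in step 10, and any E material should reach it by reversible protonation at C3 or by rotation in the ketene–oxocarbenium form of the cation, with the Z form drained irreversibly by cyclisation. Regioselectivity needs no reagent control, because the tether from O1 reaches only the two carbons next to C8a, C8 is blocked by its methoxy group, and C4a is strongly activated (ortho to the 5-benzyloxy group and to the O1-bearing carbon, para to the 7-benzyloxy group). Chemoselectivity rests on the absence of a Lewis acid and the low temperature, which should spare the benzyl ethers, on near-stoichiometric anhydride so that intermolecular trifluoroacetylation at C6 cannot compete with the six-membered closure, and on the new carbonyl group, which deactivates ring A in 18.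

Step 14
Reactants: 18 5,7-bis(benzyloxy)-3-[3-(benzyloxy)-4,5-dimethoxyphenyl]-8-methoxy-4H-chromen-4-one
Product: 19 isoirigenin, 5,7-dihydroxy-3-(3-hydroxy-4,5-dimethoxyphenyl)-8-methoxy-4H-chromen-4-one
Conditions: H2 (1 atm), Pd/C (10 wt %), THF/MeOH, rt, stopped at full debenzylation
Reagents that add atoms: none
Why: Catalytic hydrogenolysis cleaves the three aryl benzyl ethers faster than the conjugated C2–C3 bond is reduced, leaves all methyl ethers intact, and its neutral medium avoids the ring-opening and reclosure (Wessely–Moser type) that could move the methoxy group from C8 to C6.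

Compound list
1 | 2,4,6-trihydroxybenzaldehyde | O=Cc1c(O)cc(O)cc1O | starting material
2 | benzyl bromide | BrCc1ccccc1 | starting material
3 | 2,4-bis(benzyloxy)-6-hydroxybenzaldehyde | O=Cc1c(O)cc(OCc2ccccc2)cc1OCc1ccccc1 | intermediate
4 | 2,4-bis(benzyloxy)-6-(methoxymethoxy)benzaldehyde | O=Cc1c(OCOC)cc(OCc2ccccc2)cc1OCc1ccccc1 | intermediate
5 | 2,4-bis(benzyloxy)-6-(methoxymethoxy)phenyl formate | O=COc1c(OCOC)cc(OCc2ccccc2)cc1OCc1ccccc1 | intermediate
6 | 2,4-bis(benzyloxy)-6-(methoxymethoxy)phenol | Oc1c(OCOC)cc(OCc2ccccc2)cc1OCc1ccccc1 | intermediate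
7 | 1,5-bis(benzyloxy)-2-methoxy-3-(methoxymethoxy)benzene | COc1c(OCOC)cc(OCc2ccccc2)cc1OCc1ccccc1 | intermediate
8 | 3,5-bis(benzyloxy)-2-methoxyphenol | COc1c(O)cc(OCc2ccccc2)cc1OCc1ccccc1 | intermediate
9 | 3-hydroxy-4,5-dimethoxybenzaldehyde | COc1cc(C=O)cc(O)c1OC | starting material
10 | 3-(benzyloxy)-4,5-dimethoxybenzaldehyde | COc1cc(C=O)cc(OCc2ccccc2)c1OC | intermediate
11 | 1-(benzyloxy)-2,3-dimethoxy-5-[2-(methylsulfanyl)-2-(methylsulfinyl)ethenyl]benzene | COc1cc(C=C(SC)S(C)=O)cc(OCc2ccccc2)c1OC | intermediate
12 | methyl 2-[3-(benzyloxy)-4,5-dimethoxyphenyl]acetate | COC(=O)Cc1cc(OC)c(OC)c(OCc2ccccc2)c1 | intermediate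
13 | methyl (Z)-2-[3-(benzyloxy)-4,5-dimethoxyphenyl]-3-hydroxyacrylate | COC(=O)/C(=C\O)c1cc(OC)c(OC)c(OCc2ccccc2)c1 | intermediate
14 | methyl (Z)-2-[3-(benzyloxy)-4,5-dimethoxyphenyl]-3-(tosyloxy)acrylate | COC(=O)/C(=C\OS(=O)(=O)c1ccc(C)cc1)c1cc(OC)c(OC)c(OCc2ccccc2)c1 | intermediate
15 | methyl (Z)-3-[3,5-bis(benzyloxy)-2-methoxyphenoxy]-2-[3-(benzyloxy)-4,5-dimethoxyphenyl]acrylate | COC(=O)/C(=C\Oc1cc(OCc2ccccc2)cc(OCc2ccccc2)c1OC)c1cc(OC)c(OC)c(OCc2ccccc2)c1 | intermediate
16 | (Z)-3-[3,5-bis(benzyloxy)-2-methoxyphenoxy]-2-[3-(benzyloxy)-4,5-dimethoxyphenyl]acrylic acid | O=C(O)/C(=C\Oc1cc(OCc2ccccc2)cc(OCc2ccccc2)c1OC)c1cc(OC)c(OC)c(OCc2ccccc2)c1 | intermediate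
17 | (Z)-3-[3,5-bis(benzyloxy)-2-methoxyphenoxy]-2-[3-(benzyloxy)-4,5-dimethoxyphenyl]acrylic trifluoroacetic anhydride | O=C(OC(=O)C(F)(F)F)/C(=C\Oc1cc(OCc2ccccc2)cc(OCc2ccccc2)c1OC)c1cc(OC)c(OC)c(OCc2ccccc2)c1 | intermediate
18 | 5,7-bis(benzyloxy)-3-[3-(benzyloxy)-4,5-dimethoxyphenyl]-8-methoxy-4H-chromen-4-one | COc1cc(-c2coc3c(OC)c(OCc4ccccc4)cc(OCc4ccccc4)c3c2=O)cc(OCc2ccccc2)c1OC | intermediate
19 | isoirigenin | COc1cc(-c2coc3c(OC)c(O)cc(O)c3c2=O)cc(O)c1OC | target

Total step count: 14. Longest linear sequence: 9 steps (steps 1–5 and 11–14; the ring B branch, steps 6–10 and 11–14, is equally long).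

Steps most likely to fail

Step 13. The closure may suffer from four processes:
- loss or migration of benzyl groups under the acid released;
- intermolecular trifluoroacetylation of ring A;
- sluggish interconversion of the alkene isomers;
- too low an electrophilicity of the donor-stabilised acyl cation.

The fallback makes the same C4–C4a bond with reversed polarity and without acid. Setting out from 8, amine-catalysed ortho-bromination (NBS, cat. i-Pr2NH, CH2Cl2, 0 °C) should give 3,5-bis(benzyloxy)-2-bromo-6-methoxyphenol F1; both the hydrogen bond to the phenol and the smaller flanking groups direct bromine to the free ortho carbon. Vinylic substitution of 14 with this phenol (K2CO3, DMF) should give methyl (Z)-3-[3,5-bis(benzyloxy)-2-bromo-6-methoxyphenoxy]-2-[3-(benzyloxy)-4,5-dimethoxyphenyl]acrylate F2. Bromine–lithium exchange (n-BuLi, THF, −95 °C) and attack of the aryllithium on the cis ester carbonyl (Parham cyclisation) bring the route back at 18.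

Step 11. The phenoxide may attack sulfur instead of carbon, which transfers the sulfonyl group to the phenol, and the alkene geometry may erode in a long-lived carbanion. The fallback replaces the sulfonate by a leaving group that has no second electrophilic site. Setting out from 13, deoxychlorination with (chloromethylene)dimethyliminium chloride (CH2Cl2, 0 °C → rt) should give methyl (Z)-2-[3-(benzyloxy)-4,5-dimethoxyphenyl]-3-chloroacrylate F3; either geometry serves. Addition–elimination with 8 (K2CO3, cat. DABCO, DMF) brings the route back at 15.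

Step 1. Poor discrimination among the three hydroxyl groups, over-alkylation and C-benzylation of the phloroglucinol nucleus may erode the selective dibenzylation. The fallback gives up kinetic selectivity in favour of chelation-controlled deprotection. Setting out from 1, exhaustive benzylation (excess 2, K2CO3, DMF, 60 °C) should give 2,4,6-tris(benzyloxy)benzaldehyde F4. MgBr2·OEt2 (toluene/Et2O, reflux) then binds between the formyl oxygen and one ortho ether oxygen and cleaves only that benzyl group, bringing the route back at 3.

Further compounds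
F1 | step 13 | 3,5-bis(benzyloxy)-2-bromo-6-methoxyphenol | COc1c(O)c(Br)c(OCc2ccccc2)cc1OCc1ccccc1
F2 | step 13 | methyl (Z)-3-[3,5-bis(benzyloxy)-2-bromo-6-methoxyphenoxy]-2-[3-(benzyloxy)-4,5-dimethoxyphenyl]acrylate | COC(=O)/C(=C\Oc1c(Br)c(OCc2ccccc2)cc(OCc2ccccc2)c1OC)c1cc(OC)c(OC)c(OCc2ccccc2)c1
F3 | step 11 | methyl (Z)-2-[3-(benzyloxy)-4,5-dimethoxyphenyl]-3-chloroacrylate | COC(=O)/C(=C\Cl)c1cc(OC)c(OC)c(OCc2ccccc2)c1
F4 | step 1 | 2,4,6-tris(benzyloxy)benzaldehyde | O=Cc1c(OCc2ccccc2)cc(OCc2ccccc2)cc1OCc1ccccc1
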